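## Retrosynthetic overview

1. Target ⇐ C–B oxidation and exo-face hydrogenation of a norbornene boronate ⇐ intramolecular Diels–Alder reaction of a 1-alkyl-2-isopropylcyclopentadiene with an (E)-alkenylboronate, which closes ring B (the central cyclohexane) and both cyclopentane rings of the bicyclo[2.2.1]heptane at once.
2. That precursor ⇐ ring A (the bromocyclohexanol) carrying a vinyl group and an enone-terminated chain ⇐ bromonium-initiated, allylsilane-terminated cyclisation that forms the bond between the methyl-bearing quaternary carbon and the ring-fusion CH of ring A.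
3. Enabling feature: in ring A the CHBr carbon and the neighbouring quaternary C(CH3) are the two carbons of a former (E)-trisubstituted alkene, and the ring-fusion CH lies between that quaternary carbon and the tertiary carbinol C(CH3)(OH). The carbinol oxygen can therefore hold a silicon tether that makes the CH the γ-carbon of an allylsilane, and the carbinol itself is the stereocentre of (R)-linalool.
4. Cyclisation substrate ⇐ B-alkyl Suzuki–Miyaura coupling of 3-bromo-2-isopropylcyclopent-2-enone with a dienyl siloxane made from (R)-linalool (silylation, ring-closing metathesis, allylic oxidation, Wittig).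
5. Ring order: temporary oxasiline ring → ring A (key step, which also opens the siloxane) → ring B and the two norbornane rings together.

Key step: step 8

Assumption: commercial (R)-(−)-linalool of high enantiomeric purity is the only source of absolute stereochemistry; its carbinol carbon becomes the C(CH3)(OH) carbon of the target without any bond to it being broken.

## Route

Step 1
Reactants: 1 (R)-(−)-linalool; 2 allyl(chloro)dimethylsilane
Product: 3 (R)-allyl[(3,7-dimethylocta-1,6-dien-3-yl)oxy]dimethylsilane
Conditions: imidazole, DMF, 0 °C to rt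
Reagents that add atoms: allyl(chloro)dimethylsilane (2), C=CC[Si](C)(C)Cl
Why: Imidazole-promoted O-silylation of the tertiary allylic alcohol with a small chlorosilane should be clean and leaves the carbinol stereocentre untouched.

Step 2
Reactants: 3 (R)-allyl[(3,7-dimethylocta-1,6-dien-3-yl)oxy]dimethylsilane
Product: 4 (6R)-2,2,6-trimethyl-6-(4-methylpent-3-en-1-yl)-3,6-dihydro-2H-1,2-oxasiline
Conditions: second-generation Grubbs catalyst RuCl2(=CHPh)(PCy3)(H2IMes) (cat.), CH2Cl2 (dilute), 40 °C
Reagents that add atoms: none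
Why: Silicon-tethered ring-closing metathesis should give the six-membered cis-allylsiloxane because the ruthenium carbene loads on the unhindered allylsilane terminus and closes onto the vinyl group faster than it can engage the trisubstituted alkene; no stereocentre is formed.

Step 3
Reactants: 4 (6R)-2,2,6-trimethyl-6-(4-methylpent-3-en-1-yl)-3,6-dihydro-2H-1,2-oxasiline
Product: 6 (E)-2-methyl-5-[(6R)-2,2,6-trimethyl-3,6-dihydro-2H-1,2-oxasilin-6-yl]pent-2-enal, via allylic alcohol 5 (not isolated)
Conditions: SeO2 (cat.), t-BuOOH, salicylic acid (cat.), CH2Cl2, rt; then MnO2, CH2Cl2, rt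
Reagents that add atoms: tert-butyl hydroperoxide, CC(C)(C)OO (terminal oxidant; the oxygen is passed on by catalytic SeO2, O=[Se]=O)
Why: Riley allylic oxidation (ene reaction then [2,3]-shift) should select the (E)-methyl group of the most electron-rich alkene, and MnO2 should then converge alcohol and aldehyde to the (E)-enal with the alkene geometry retained.

Step 4
Reactants: 6 (E)-2-methyl-5-[(6R)-2,2,6-trimethyl-3,6-dihydro-2H-1,2-oxasilin-6-yl]pent-2-enal; 7 methyltriphenylphosphonium bromide
Product: 8 (6R)-2,2,6-trimethyl-6-[(E)-4-methylhexa-3,5-dien-1-yl]-3,6-dihydro-2H-1,2-oxasiline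
Conditions: KN(SiMe3)2, THF, 0 °C; then 6, −78 °C to rt
Reagents that add atoms: methyltriphenylphosphonium bromide (7), C[P+](c1ccccc1)(c1ccccc1)c1ccccc1.[Br-]
Why: Wittig methylenation of the enal should give the terminal diene without touching the (E)-trisubstituted alkene or the siloxane.

Step 5
Reactants: 9 succinic anhydride; 10 3-methylbutanoyl chloride
Product: 11 2-isopropylcyclopentane-1,3-dione
Conditions: AlCl3, MeNO2, 80 °C; aqueous HCl work-up
Reagents that add atoms: none
Why: AlCl3-mediated double C-acylation of the enolisable acid chloride by succinic anhydride with loss of CO2 is the standard cyclocondensation route to 2-alkylcyclopentane-1,3-diones; no stereocentre is involved.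

Step 6
Reactants: 11 2-isopropylcyclopentane-1,3-dione
Product: 12 3-bromo-2-isopropylcyclopent-2-en-1-one
Conditions: PPh3, Br2, Et3N, CH2Cl2, 0 °C to rt
Reagents that add atoms: bromine, BrBr
Why: Ph3PBr2 should convert the enol of the symmetric 1,3-dione into the vinylogous acid bromide, and the symmetry of the dione removes any regiochemical question.

Step 7
Reactants: 8 (6R)-2,2,6-trimethyl-6-[(E)-4-methylhexa-3,5-dien-1-yl]-3,6-dihydro-2H-1,2-oxasiline; 12 3-bromo-2-isopropylcyclopent-2-en-1-one
Product: 14 2-isopropyl-3-[(E)-3-methyl-6-[(6R)-2,2,6-trimethyl-3,6-dihydro-2H-1,2-oxasilin-6-yl]hex-3-en-1-yl]cyclopent-2-en-1-one, via alkylborane 13 (not isolated)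
Conditions: 9-BBN, THF, 0 °C to rt; then 12, PdCl2(dppf) (cat.), AsPh3 (cat.), K3PO4, DMF, 50 °C
Reagents that add atoms: none
Why: 9-BBN should hydroborate only the terminal vinyl group of the diene (the ring cis-alkene and the trisubstituted alkene are too hindered), and B-alkyl Suzuki–Miyaura coupling with the activated β-bromo enone then forges the sp3–sp2 bond under near-anhydrous base that spares the siloxane.

Step 8
Reactants: 14 2-isopropyl-3-[(E)-3-methyl-6-[(6R)-2,2,6-trimethyl-3,6-dihydro-2H-1,2-oxasilin-6-yl]hex-3-en-1-yl]cyclopent-2-en-1-one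
Product: 16 (1R,2S,3S,4S)-4-bromo-1,3-dimethyl-3-[2-(2-isopropyl-3-oxocyclopent-1-en-1-yl)ethyl]-2-vinylcyclohexan-1-ol, via aryloxysilyl ether 15 (not isolated)
Conditions: 2,4,4,6-tetrabromocyclohexa-2,5-dien-1-one, MeNO2, −20 °C; then aqueous K2CO3, THF, rt
Reagents that add atoms: 2,4,4,6-tetrabromocyclohexa-2,5-dien-1-one, O=C1C(Br)=CC(Br)(Br)C=C1Br
Why: Proposed new method: Br+ from the bromodienone is delivered to the (E)-trisubstituted alkene, the bromonium ion is opened at its tertiary terminus by the γ-carbon of the tethered cyclic allylsiloxane (anti SE2′), and the β-silyl cation is collapsed by 2,4,6-tribromophenoxide attack at silicon, which releases the vinyl group and leaves the carbinol oxygen as a silyl ether that the carbonate work-up hydrolyses. The closest known reaction types are bromonium-initiated cation–olefin cyclisations with arene or alkene terminators and epoxide- or acetal-initiated cyclisations terminated by allylsilanes; joining a halonium initiator to an allylsilane terminator is the unprecedented element. Ring A closes through a six-membered chair transition state, endo with respect to the two bromonium carbons and 6-exo-trig with respect to the allylsilane π-bond. Anti addition across the (E)-alkene fixes the CHBr carbon (bromine equatorial) relative to the new quaternary carbon (methyl axial, chain equatorial); the ring-fusion CH is set by attack anti to the C–Si bond with the nascent vinyl group equatorial; and the absolute sense of all three follows from the (R)-carbinol, because the cis-fused bicyclic transition state puts the siloxane oxygen axial and the carbinol methyl equatorial, avoiding a 1,3-diaxial methyl–methyl contact with the incoming quaternary centre. The step needs Br+ to choose the trisubstituted alkene over the allylsilane π-bond and needs C- rather than O-capture: the first should follow from the cis-disubstituted, alkoxysilyl-deactivated allylsilane whose C–Si bond lies near the π-nodal plane in the ground state, together with reversible Br+ transfer between alkenes, and the second from the low nucleophilicity of a hindered tertiary siloxane oxygen. The tetrasubstituted enone is electron-poor and should be a spectator.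

Step 9
Reactants: 16 (1R,2S,3S,4S)-4-bromo-1,3-dimethyl-3-[2-(2-isopropyl-3-oxocyclopent-1-en-1-yl)ethyl]-2-vinylcyclohexan-1-ol
Product: 18 (1S,2S,3S,6R)-3-bromo-6-hydroxy-2,6-dimethyl-2-[2-(2-isopropyl-3-oxocyclopent-1-en-1-yl)ethyl]cyclohexane-1-carbaldehyde, via vicinal diol 17 (not isolated)
Conditions: OsO4 (cat.), NaIO4, 2,6-lutidine, dioxane–H2O, rt
Reagents that add atoms: sodium periodate, [Na+].[O-]I(=O)(=O)=O (the oxygen is passed on by catalytic OsO4, O=[Os](=O)(=O)=O)
Why: Lemieux–Johnson cleavage should act only on the vinyl group (the tetrasubstituted enone is inert to OsO4), and the buffered medium avoids retro-aldol cleavage while the formyl group stays in the thermodynamically preferred equatorial position.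

Step 10
Reactants: 18 (1S,2S,3S,6R)-3-bromo-6-hydroxy-2,6-dimethyl-2-[2-(2-isopropyl-3-oxocyclopent-1-en-1-yl)ethyl]cyclohexane-1-carbaldehyde; 19 2-(dichloromethyl)-4,4,5,5-tetramethyl-1,3,2-dioxaborolane
Product: 20 (1R,2S,3S,4S)-4-bromo-1,3-dimethyl-3-[2-(2-isopropyl-3-oxocyclopent-1-en-1-yl)ethyl]-2-[(E)-2-(4,4,5,5-tetramethyl-1,3,2-dioxaborolan-2-yl)vinyl]cyclohexan-1-ol
Conditions: CrCl2, LiI, THF, rt
Reagents that add atoms: 2-(dichloromethyl)-4,4,5,5-tetramethyl-1,3,2-dioxaborolane (19), ClC(Cl)B1OC(C)(C)C(C)(C)O1
Why: Takai–Utimoto olefination with the geminal dichromium reagent should give the (E)-alkenylboronate selectively, is chemoselective for the aldehyde over the ketone, and is non-basic, so the β-hydroxy aldehyde is not cleaved.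

Step 11
Reactants: 20 (1R,2S,3S,4S)-4-bromo-1,3-dimethyl-3-[2-(2-isopropyl-3-oxocyclopent-1-en-1-yl)ethyl]-2-[(E)-2-(4,4,5,5-tetramethyl-1,3,2-dioxaborolan-2-yl)vinyl]cyclohexan-1-ol
Product: 21 (1R,2S,3S,4S)-4-bromo-3-[2-(3-hydroxy-2-isopropylcyclopent-1-en-1-yl)ethyl]-1,3-dimethyl-2-[(E)-2-(4,4,5,5-tetramethyl-1,3,2-dioxaborolan-2-yl)vinyl]cyclohexan-1-ol (both epimers at the cyclopentenol carbon)
Conditions: NaBH4, CeCl3·7H2O, MeOH, −40 °C
Reagents that add atoms: none
Why: Luche reduction should give clean 1,2-reduction of the enone; the new carbinol centre is inconsequential because step 12 removes it.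

Step 12
Reactants: 21 (1R,2S,3S,4S)-4-bromo-3-[2-(3-hydroxy-2-isopropylcyclopent-1-en-1-yl)ethyl]-1,3-dimethyl-2-[(E)-2-(4,4,5,5-tetramethyl-1,3,2-dioxaborolan-2-yl)vinyl]cyclohexan-1-ol
Product: 24 tetracyclic norbornene boronate (isopropyl on the ring alkene; boronate endo; ring B fused through the bridgehead and the exo position), via allylic mesylate 22 (not isolated), via cyclopentadiene 23 (not isolated)
Conditions: MsCl, Et3N, CH2Cl2, −20 °C to rt; filtration through basic Al2O3; then toluene (high dilution), BHT, 120 °C
Reagents that add atoms: none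
Why: Selective mesylation of the secondary allylic alcohol and elimination should give directly the 1-alkyl-2-isopropylcyclopenta-1,3-diene whose substituted terminus carries the tether, and on heating this should undergo intramolecular Diels–Alder cycloaddition with the (E)-alkenylboronate through a chair-like six-membered tether in which the ring-A carbon ends exo and boron endo (E-alkene), the boron-bearing carbon sits equatorial on ring B to avoid the angular methyl, and A(1,3) strain fixes the reacting alkene face, so that both bridgeheads, the ring-fusion CH and the boron-bearing carbon are set together.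

Step 13
Reactants: 24 tetracyclic norbornene boronate
Product: 25 tetracyclic norbornane boronate (isopropyl endo)
Conditions: H2 (1 atm), PtO2, EtOAc, rt
Reagents that add atoms: none
Why: Heterogeneous hydrogenation should deliver hydrogen to the exo face of the norbornene (the side of the one-carbon bridge; the endo face is blocked by the endo boronate), which places the isopropyl group endo, and the secondary bromide should survive these neutral conditions.

Step 14
Reactants: 25 tetracyclic norbornane boronate (isopropyl endo)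
Product: 27 CNP0295684.1, via borate ester 26 (not isolated)
Conditions: NaBO3·4H2O, THF–H2O, rt
Reagents that add atoms: sodium perborate tetrahydrate NaBO3·4H2O, [Na+].[O-]OB=O
Why: Oxidation of the secondary C–B bond proceeds by 1,2-migration with retention and should therefore give the endo alcohol under mild conditions that leave the alkyl bromide intact.

## Compound list

1 | (R)-(−)-linalool, (3R)-3,7-dimethylocta-1,6-dien-3-ol | CC(C)=CCC[C@@](C)(O)C=C | starting material
2 | allyl(chloro)dimethylsilane | C=CC[Si](C)(C)Cl | starting material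
3 | (R)-allyl[(3,7-dimethylocta-1,6-dien-3-yl)oxy]dimethylsilane | CC(C)=CCC[C@@](C)(O[Si](C)(C)CC=C)C=C | intermediate
4 | (6R)-2,2,6-trimethyl-6-(4-methylpent-3-en-1-yl)-3,6-dihydro-2H-1,2-oxasiline | CC(C)=CCC[C@@]1(C)O[Si](C)(C)CC=C1 | intermediate
5 | (E)-2-methyl-5-[(6R)-2,2,6-trimethyl-3,6-dihydro-2H-1,2-oxasilin-6-yl]pent-2-en-1-ol | OC/C(C)=C/CC[C@@]1(C)O[Si](C)(C)CC=C1 | intermediate (not isolated)
6 | (E)-2-methyl-5-[(6R)-2,2,6-trimethyl-3,6-dihydro-2H-1,2-oxasilin-6-yl]pent-2-enal | O=C/C(C)=C/CC[C@@]1(C)O[Si](C)(C)CC=C1 | intermediate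
7 | methyltriphenylphosphonium bromide | C[P+](c1ccccc1)(c1ccccc1)c1ccccc1.[Br-] | starting material
8 | (6R)-2,2,6-trimethyl-6-[(E)-4-methylhexa-3,5-dien-1-yl]-3,6-dihydro-2H-1,2-oxasiline | C=C/C(C)=C/CC[C@@]1(C)O[Si](C)(C)CC=C1 | intermediate
9 | succinic anhydride | O=C1CCC(=O)O1 | starting material
10 | 3-methylbutanoyl chloride | CC(C)CC(Cl)=O | starting material
11 | 2-isopropylcyclopentane-1,3-dione | CC(C)C1C(=O)CCC1=O | intermediate
12 | 3-bromo-2-isopropylcyclopent-2-en-1-one | CC(C)C1=C(Br)CCC1=O | intermediate
13 | 9-[(E)-3-methyl-6-[(6R)-2,2,6-trimethyl-3,6-dihydro-2H-1,2-oxasilin-6-yl]hex-3-en-1-yl]-9-borabicyclo[3.3.1]nonane | B1(CC/C(C)=C/CC[C@@]2(C)O[Si](C)(C)CC=C2)C2CCCC1CCC2 | intermediate (not isolated)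
14 | 2-isopropyl-3-[(E)-3-methyl-6-[(6R)-2,2,6-trimethyl-3,6-dihydro-2H-1,2-oxasilin-6-yl]hex-3-en-1-yl]cyclopent-2-en-1-one | O=C1CCC(CC/C(C)=C/CC[C@@]2(C)O[Si](C)(C)CC=C2)=C1C(C)C | intermediate
15 | dimethyl(2,4,6-tribromophenoxy)silyl ether of 16 at the tertiary carbinol oxygen | O=C1CCC(CC[C@]2(C)[C@@H](Br)CC[C@@](C)(O[Si](C)(C)Oc3c(Br)cc(Br)cc3Br)[C@H]2C=C)=C1C(C)C | intermediate (not isolated)
16 | (1R,2S,3S,4S)-4-bromo-1,3-dimethyl-3-[2-(2-isopropyl-3-oxocyclopent-1-en-1-yl)ethyl]-2-vinylcyclohexan-1-ol (OH axial and cis to the ring methyl; vinyl and Br equatorial) | O=C1CCC(CC[C@]2(C)[C@@H](Br)CC[C@@](C)(O)[C@H]2C=C)=C1C(C)C | intermediate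
17 | vicinal diol from dihydroxylation of the vinyl group of 16 (both epimers at the new carbinol carbon) | O=C1CCC(CC[C@]2(C)[C@@H](Br)CC[C@@](C)(O)[C@H]2C(O)CO)=C1C(C)C | intermediate (not isolated)
18 | (1S,2S,3S,6R)-3-bromo-6-hydroxy-2,6-dimethyl-2-[2-(2-isopropyl-3-oxocyclopent-1-en-1-yl)ethyl]cyclohexane-1-carbaldehyde | O=C1CCC(CC[C@]2(C)[C@@H](Br)CC[C@@](C)(O)[C@H]2C=O)=C1C(C)C | intermediate
19 | 2-(dichloromethyl)-4,4,5,5-tetramethyl-1,3,2-dioxaborolane | ClC(Cl)B1OC(C)(C)C(C)(C)O1 | starting material
20 | (1R,2S,3S,4S)-4-bromo-1,3-dimethyl-3-[2-(2-isopropyl-3-oxocyclopent-1-en-1-yl)ethyl]-2-[(E)-2-(4,4,5,5-tetramethyl-1,3,2-dioxaborolan-2-yl)vinyl]cyclohexan-1-ol | O=C1CCC(CC[C@]2(C)[C@@H](Br)CC[C@@](C)(O)[C@H]2/C=C/B3OC(C)(C)C(C)(C)O3)=C1C(C)C | intermediate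
21 | (1R,2S,3S,4S)-4-bromo-3-[2-(3-hydroxy-2-isopropylcyclopent-1-en-1-yl)ethyl]-1,3-dimethyl-2-[(E)-2-(4,4,5,5-tetramethyl-1,3,2-dioxaborolan-2-yl)vinyl]cyclohexan-1-ol (both epimers at the cyclopentenol carbon) | OC1CCC(CC[C@]2(C)[C@@H](Br)CC[C@@](C)(O)[C@H]2/C=C/B3OC(C)(C)C(C)(C)O3)=C1C(C)C | intermediate
22 | secondary allylic methanesulfonate of 21 | CS(=O)(=O)OC1CCC(CC[C@]2(C)[C@@H](Br)CC[C@@](C)(O)[C@H]2/C=C/B3OC(C)(C)C(C)(C)O3)=C1C(C)C | intermediate (not isolated)
23 | 1-alkyl-2-isopropylcyclopenta-1,3-diene (drawn as the reactive tautomer; in equilibrium with its [1,5]-hydrogen-shift isomers) | C1=CCC(CC[C@]2(C)[C@@H](Br)CC[C@@](C)(O)[C@H]2/C=C/B3OC(C)(C)C(C)(C)O3)=C1C(C)C | intermediate (not isolated)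
24 | tetracyclic norbornene boronate: target skeleton with a double bond between the isopropyl-bearing carbon and the adjacent CH, and pinacolboryl (endo) in place of the secondary hydroxyl | CC(C)C1=C[C@H]2C[C@@]13CC[C@]1(C)[C@@H](Br)CC[C@@](C)(O)[C@H]1[C@@H]3[C@H]2B4OC(C)(C)C(C)(C)O4 | intermediate
25 | tetracyclic norbornane boronate: target with pinacolboryl (endo) in place of the secondary hydroxyl; isopropyl endo | CC(C)[C@@H]1C[C@H]2C[C@@]13CC[C@]1(C)[C@@H](Br)CC[C@@](C)(O)[C@H]1[C@@H]3[C@H]2B4OC(C)(C)C(C)(C)O4 | intermediate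
26 | pinacol borate ester of the target at the secondary (endo) oxygen | CC(C)[C@@H]1C[C@H]2C[C@@]13CC[C@]1(C)[C@@H](Br)CC[C@@](C)(O)[C@H]1[C@@H]3[C@H]2OB4OC(C)(C)C(C)(C)O4 | intermediate (not isolated)
27 | CNP0295684.1 | CC(C)[C@@H]1C[C@H]2C[C@@]13CC[C@]1(C)[C@@H](Br)CC[C@@](C)(O)[C@H]1[C@@H]3[C@H]2O | target

## Step count and risks

Total: 14 steps. Longest linear sequence: 12 steps (steps 1–4 and 7–14); steps 5 and 6 make the coupling partner 12.

Steps most likely to fail:

1. Step 8 (proposed new method). Br+ may be consumed at the allylsilane π-bond (bromodesilylation), the bromonium ion may be captured by the siloxane oxygen (bromoetherification), or the chair preference set by the carbinol may be too small for clean diastereocontrol. The fallback sets out from 14 and returns at 16, and it delivers bromine as bromide so that no free Br+ meets the allylsilane. Shi epoxidation of the trisubstituted alkene of 14 (fructose-derived ketone catalyst of the enantiomeric series that gives the face shown, KHSO5, buffered MeCN–H2O) should give the epoxide F1. Regioselective SN2 opening at the secondary carbon with Li2NiBr4 in THF should give the anti bromohydrin F2. BF3·OEt2 in CH2Cl2 at −78 °C should then ionise the tertiary alcohol with anchimeric assistance by bromine, and the allylsiloxane closes ring A in the ordinary Lewis-acid allylsilane-terminated manner. Double inversion at the quaternary carbon and the aqueous K2CO3 work-up return 16.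

2. Step 12. [1,5]-Hydrogen shifts may feed a regioisomeric cyclopentadiene tautomer into the cycloaddition, intermolecular dimerisation may compete at the hindered diene terminus, or the tether may not control the face. The fallback sets out from 20 and returns at 24, and it uses a diene whose termini are fixed. Kinetic enolisation of 20 (LiN(SiMe3)2, THF, −78 °C, then t-BuMe2SiCl) should give the cross-conjugated silyl dienol ether F3, which cannot tautomerise and is more electron-rich. Its intramolecular Diels–Alder reaction at 40–80 °C should give the silyl enol ether cycloadduct F4. CsF and PhNTf2 should convert this regiospecifically (enolisation toward the bridgehead is impossible) into the enol triflate F5. Reduction with Pd(OAc)2, PPh3, Bu3N and HCO2H in DMF should then give 24.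

3. Step 7. Slow transmetalation and competing β-hydride elimination or protodeboronation at the hindered β-bromo enone, or base-induced cleavage of the siloxane, may starve the coupling. The fallback sets out from 8 and returns at 14, and it replaces cross-coupling by carbonyl addition. Hydroboration of 8 with 9-BBN followed by I2 and NaOMe should give the primary iodide F6. Dione 11 with ethanol and catalytic TsOH should give the vinylogous ester F7. Lithium–iodine exchange on F6 (t-BuLi, Et2O, −78 °C) and 1,2-addition to F7 should give the tertiary carbinol F8, which on mild aqueous acid (oxalic acid) should undergo Stork–Danheiser transposition to 14.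

## Further compounds

F1 | step 8 | 2-isopropyl-3-[2-[(2R,3R)-2-methyl-3-[2-[(6R)-2,2,6-trimethyl-3,6-dihydro-2H-1,2-oxasilin-6-yl]ethyl]oxiran-2-yl]ethyl]cyclopent-2-en-1-one (trans epoxide of the trisubstituted alkene of 14) | O=C1CCC(CC[C@@]2(C)O[C@@H]2CC[C@@]3(C)O[Si](C)(C)CC=C3)=C1C(C)C
F2 | step 8 | anti bromohydrin from F1 (tertiary OH, secondary Br) | O=C1CCC(CC[C@](O)(C)[C@@H](Br)CC[C@@]2(C)O[Si](C)(C)CC=C2)=C1C(C)C
F3 | step 12 | tert-butyldimethylsilyl dienol ether of 20 (2-silyloxy-1,3-diene with the tether on a diene terminus) | CC(C)C1=C(CC[C@]2(C)[C@@H](Br)CC[C@@](C)(O)[C@H]2/C=C/B3OC(C)(C)C(C)(C)O3)CC=C1O[Si](C)(C)C(C)(C)C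
F4 | step 12 | cycloadduct of F3 (24 bearing tert-butyldimethylsilyloxy on the alkene CH carbon) | CC(C)C1=C(O[Si](C)(C)C(C)(C)C)[C@H]2C[C@@]13CC[C@]1(C)[C@@H](Br)CC[C@@](C)(O)[C@H]1[C@@H]3[C@H]2B4OC(C)(C)C(C)(C)O4
F5 | step 12 | enol triflate corresponding to F4 | CC(C)C1=C(OS(=O)(=O)C(F)(F)F)[C@H]2C[C@@]13CC[C@]1(C)[C@@H](Br)CC[C@@](C)(O)[C@H]1[C@@H]3[C@H]2B4OC(C)(C)C(C)(C)O4
F6 | step 7 | (6R)-6-[(E)-6-iodo-4-methylhex-3-en-1-yl]-2,2,6-trimethyl-3,6-dihydro-2H-1,2-oxasiline | ICC/C(C)=C/CC[C@@]1(C)O[Si](C)(C)CC=C1
F7 | step 7 | 3-ethoxy-2-isopropylcyclopent-2-en-1-one | CCOC1=C(C(C)C)C(=O)CC1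
F8 | step 7 | 3-ethoxy-2-isopropyl-1-[(E)-3-methyl-6-[(6R)-2,2,6-trimethyl-3,6-dihydro-2H-1,2-oxasilin-6-yl]hex-3-en-1-yl]cyclopent-2-en-1-ol (both carbinol epimers) | CCOC1=C(C(C)C)C(O)(CC/C(C)=C/CC[C@@]2(C)O[Si](C)(C)CC=C2)CC1
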